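Slowness was what I distrusted here: the ring opens again more slowly than it closes, but a slow step still runs for as long as the flask does.

    starting material ⇌ ring (K1 = 10.5, k1 = 0.149 min⁻¹)
    2 starting material → open dimer (k2 = 0.113 M⁻¹ min⁻¹)
    starting material + protic impurity → quenched substrate (k3 = 0.0887 M⁻¹ min⁻¹)
    starting material ⇌ dormant form (K4 = 2.78, k4 = 0.00427 min⁻¹)

all flasks: protic impurity 0.200 M
- dusk: starting material 0.40 M; one stirred flow tank at steady state, fed with the mixture as stated, mean residence time 2.0 h
- dawn: starting material 0.40 M; everything together in a closed stirred flask, run for 2.0 h; time 2.0 h
- midnight: starting material 0.40 M (fed, over 2.00 h); a stirred flask in which starting material is dosed at a steady rate over 2.00 h without added volume, worked up at 2.0 h; time 2.0 h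

- the set-up with the highest amount of ring at the outlet or at the end, in percent of the starting material put in ("none" if the first two lie within 2 percentage points) (dusk / dawn / midnight / none)
- amount of ring at the outlet or at the end, in percent of the starting material put in, dusk
- amount of ring at the outlet or at the end, in percent of the starting material put in, dawn
- amount of ring at the outlet or at the end, in percent of the starting material put in, midnight

- in percentages every species weighs as the starting material in it: one open dimer counts as two
- for a step with 2 of a species take k times the square, and two of it per event
- the stated concentrations are those of everything mixed, before any reaction; amounts are the same in each set-up
- the feed brings no volume worth counting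
- run time (dawn): 2.0 h

I reckoned the closed flask, dawn, in two ways. The first shared out the starting material by the starting rates, with [starting material] and [protic impurity] held at their charges, and gave the ring 57.0%. The second counted turnovers. Over the run, closure makes 17.9 turnovers and opening 1.70, so in dawn I could not treat the ring as a final product.

I therefore let [starting material] fall from its charge, integrated the ring's share over that fall, and got a first split of 69.9%. After the split in dawn, I took ring and starting material as one pool, 91.3% of it ring. Free starting material is one part in 11.5 of that pool, and it still reacts with the protic impurity, pseudo-first-order at the charged [protic impurity], and goes to the dormant form, whose return I dropped. Counting these two routes and leaving dimer out of the drain, I put the pool's drain at 0.00191 min⁻¹. This rate times the time spent in the pool is the leak count, 0.230 in dawn. Split, decay over that count and the ring's part of the pool together gave 50.8%.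

The two ways parted by 6.2 percentage points, and the first one cheated. It kept dimer running at the charged level, although closure alone, forward rate, has a half-life of 0.078 h, shorter than the run, and it let no ring return. I committed to the second figure.

The forecast chose midnight, with 62.5% for dusk, 56.5% for dawn and 66.5% for midnight, on the ground that “keeping free starting material low favours the ring”. Its dawn figure stood above mine.

The simulation gave 62.5% for dusk, 53.5% for dawn and 67.9% for midnight, so midnight came out best, and dawn stood above my figure. In dawn, the half-life of starting material by the forward rate of closure alone, 0.078 h, lay far below the run of 2.0 h. My estimated leak time of 8.73 h lay far above the run, which is the leak count of 0.230 read the other way. In midnight, evenly dosed starting material spent on average half the run in the pool, so I put its count at 0.115. Assuming a split free of dimer, I reckoned 70.9% from that count, and midnight held 67.9%.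

The constants are those of an exercise.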